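The winter run, charged with 0.40 M of solid substrate, still holds 13 % of it at 20.0 h, so it has dissolved at 0.0174 M h⁻¹. The spring run, with half that charge, gives 0.0167 M h⁻¹ up to 8.00 h, about the same. Meanwhile the midnight run at 8.00 h reads [dissolved substrate] at 1 % against 60 % of target, so going into solution is the rate-limiting step there while solid lasts.

| setting | spring | midnight | winter | flask |
|---|---|---|---|---|
| solid substrate | 0.20 M | 0.20 M | 0.40 M | 0.20 M |
| reagent | 0.80 equiv | 1.8 equiv | 1.2 equiv | 1.20 equiv |
| remark | run made earlier | run made earlier | run made earlier |  |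
| time |  |  |  | 25 h |

| run | time / h | target / % | dissolved substrate / % | solid substrate / % |
|---|---|---|---|---|
| spring | 4.00 | 31 | 2 | 66 |
| spring | 8.00 | 50 | 6 | 33 |
| spring | 10.0 | 51 | 19 | 18 |
| spring | 15.0 | 50 | 28 | 1 |
| spring | 20.0 | 54 | 27 | 0 |
| spring | 25.0 | 49 | 24 | 3 |
| midnight | 4.00 | 33 | 1 | 67 |
| midnight | 8.00 | 60 | 1 | 30 |
| midnight | 10.0 | 75 | 3 | 12 |
| midnight | 15.0 | 76 | 0 | 0 |
| midnight | 20.0 | 69 | 0 | 0 |
| midnight | 25.0 | 67 | 0 | 0 |
| winter | 5.00 | 20 | 1 | 80 |
| winter | 10.0 | 38 | 3 | 56 |
| winter | 15.0 | 51 | 2 | 33 |
| winter | 20.0 | 67 | 1 | 13 |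
| winter | 25.0 | 71 | 3 | 0 |

(each reading ± 1.5 percentage points)

- solid, in amounts per volume of the solution: solid substrate
- what may be going on: dissolved substrate + reagent -> target; target <-> isomer of the product; solid substrate <-> dissolved substrate; reagent <-> dormant form
- at the start none of the solid substrate is in solution
- dissolved substrate means what is dissolved; the solid is not counted in it

- target at 25 h, in percent of the solid substrate charged
- concentration of dissolved substrate in solution at 25 h, in percent of saturation

I divide the charge by the winter rate and get 11.5 h for the new flask, the clearing time: how long the solid lasts at that rate. At the winter charge it is 23.0 h, close to the whole reading time, so I leave the charge at 0.20 M. That gives the flask 13.5 h after clearing, longer than the 3.51 h after which the midnight run, with the same charge of solid substrate but 1.8 equiv of reagent, reads 0 % dissolved. With 1.20 equiv the reagent exceeds the charge, so I expect [dissolved substrate] near zero at 25 h.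

The forecast gives 65 % of target and 6 % of saturation, expecting that “the leftover substrate should mostly be consumed”.

The flask gives 67.5 % of target and 0 % of saturation.

    dissolved substrate + reagent → target (k = 0.0400 M⁻¹ s⁻¹)
    target ⇌ isomer of the product (K = 0.600, k = 1.20 × 10⁻⁵ s⁻¹)
    solid substrate ⇌ dissolved substrate, rate k3*(cs3 - [dissolved substrate]) while solid is left; crystals form when [dissolved substrate] > cs3 (solubility = 0.100 M, k = 4.90 × 10⁻⁵ s⁻¹)
    reagent ⇌ dormant form (K = 1.60, k = 4.10 × 10⁻⁵ s⁻¹)

The flask reads 0 % of solid substrate at 12.5 h, just after the clearing time of 11.5 h. In the neighbouring flask, with 0.80 M of solid substrate and the same equivalents and time, the same reckoning gives a clearing time of 46.0 h, longer than the 25 h of reading. A steady rate then leaves 45.7 % of the charge as solid at that time. That neighbouring flask reads 45.1 % of solid substrate and 41.0 % of target.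

Readings and results are simulated from invented constants, noise included.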